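Readings and results come from a simulation for an exercise, and the scatter is random.

The flask is charged thinner than the west run, 0.10 M against 0.15 M, with the same feed time and equivalents, so we ask how a percent reading follows the charge.

| flask | substrate | reagent in the second phase | remark | time | volume of the second phase over the first |
|---|---|---|---|---|---|
| west | 0.15 M (fed, over 2.5 d) | 1.3 equiv | run made earlier |  |  |
| flask | 0.10 M (fed, over 2.5 d) | 1.30 equiv |  | 15 d | 2.0 |

west run (percent of the substrate charged)

| time / d | target / % |
|---|---|
| 0.625 | 3.4 |
| 1.25 | 10.9 |
| 1.67 | 14.7 |
| 2.50 | 22.5 |
| 3.00 | 25.6 |

(readings scatter by 0.3 percentage points)

- in the second phase: reagent in the second phase; everything else is in the first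
- charges count per volume of the first phase; a concentration in a rate is the amount of a species over the volume of its own phase; every rate counts per litre of the first phase
- the earlier runs hold the two phases in the same ratio of volumes as the flask asked about
- percentages count the whole charge, also what has not yet gone in

* time, not beyond 15 d, at which the flask holds most target
* the amount of target, in percent of the substrate charged, at that time
* the first time at which target reaches 9.3%, in the same percent, in d

**Lower bound.** If the rate is first order overall, the percent curve doesn't move with the charge, and the west curve, read between its points, reaches 9.3% at 1.12 d.

**Upper bound.** If the rate is second order, target scales with the charge ratio 0.667. The flask then needs the west reading 13.9%, which comes at 1.59 d.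

**Second round.** We put that time back in. By then 63.5% has been fed, and if we count target as what has reacted, our reckoning puts more unreacted substrate in the flask than in the west run, 54.2% against 49.6%, a gain of 1.09 at that moment. Crediting half of the excess as the mean, the factor rises to 0.698 and the upper bound falls to 1.52 d. So we commit to a charge exponent, the power of the charge ratio by which a percent reading moves at a given time with equivalents and feed time held, of at most 0.887. It is the apparent reaction order less one.

**Best amount.** The west run still rises at 3.00 d, reading 25.6%, so we estimate the flask's best at no less than 17.9%. We leave its time open.

**The result.** The forecast gives 1.6 d, above our bracket, and 22% at 15 d, saying “No target loss is evident, so the maximum falls at the end.” The flask reaches the level at 1.25 d, inside the bracket, and holds its best, 31.1%, at 6.07 d.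

    reagent in the reaction phase ⇌ reagent in the second phase, rate k1*([reagent in the reaction phase] - [reagent in the second phase]/K1) per volume of the first phase (partition coefficient = 2.40, kL = 7.60 × 10⁻⁶ s⁻¹)
    substrate + reagent in the reaction phase ⇌ target (K = 260 M⁻¹, k = 8.30 × 10⁻⁴ M⁻¹ s⁻¹)
    reagent in the reaction phase + target → over-reacted product (k = 4.20 × 10⁻⁴ M⁻¹ s⁻¹)

**Thin neighbour.** At 2.50 d the flask holds 21.1% against the west reading 22.5%, an exponent of 0.153, below 0.887. We reckon the same way for a neighbour charged at 0.025 M, now on best amounts, whose times may differ. Exponent zero keeps the flask's 31.1%, and 0.887 lowers it to 9.09%. The neighbour's best is 27.2%, an exponent of 0.0967.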